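**Retrosynthetic overview**

1. The last ring is the cyclobutane. It is closed by a transannular crossed [2+2] photocycloaddition of an 11-membered (E,Z,E)-humulatrienone that already carries both esters; the same step also closes the cyclohexenone and the seven-membered ring (ring order: 11-membered carbocycle first, then 6/7/4 together).
2. Enabling feature (humulane numbering: C11 = ketone carbon, C1=C2(Me), C3–O, C4, C5–O, C6Me2, C7=C8, C9(Me)=C10): the cyclobutane C1–C2–C8–C7 is bridged 1,3 by C11(=O)–C10=C9 on one face and by C3–C4–C5–C6 on the other. Cleaving C1–C7 and C2–C8 therefore unfolds the tricycle into two E-alkenes (enone C1=C2 and dienone terminus C7=C8) that face each other across a humulane ring.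
3. Trienone: Nozaki–Hiyama–Kishi macrocyclisation (C1–C11) of a seco iodo-dienal, then oxidation.
4. Seco chain: boron aldol (C3–C4) of an East methyl ketone with (E)-3-iodo-2-methylpropenal, 1,3-anti reduction, then angelate at C3 and epoxy ester at C5.
5. East ketone: Heck coupling of 3,3-dimethylpent-4-en-2-one with a (Z)-3-iodobut-2-enyl silyl ether. Epoxy acid: Sharpless epoxidation of tiglyl alcohol, then oxidation.

Key step: step 17

Remark 1: the C5 acyl group is taken exactly as drawn, (2S,3R)-2,3-dimethyloxirane-2-carboxylate (methyl groups cis, i.e. the epoxide of the E-acid), and is made as such from tiglyl alcohol.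
Remark 2: humulane numbering (line 2 above) is used in the text for chain and ring atoms. The sense of induction of the Ipc reagent in step 9 and of the tartrate in step 7 is assigned by analogy and should be confirmed on the first run (Mosher ester / optical rotation).

**Route**

Step 1
Reactants: 1 but-2-yn-1-ol
Product: 3 (Z)-3-iodobut-2-en-1-ol, via cyclic alkenylalanate 2 (not isolated)
Conditions: Red-Al, THF, 0 °C → rt; EtOAc; then I2, THF, −78 → 0 °C
Reagents that add atoms: iodine, II
Why: Alkoxide-directed trans-hydroalumination of the propargylic alcohol places aluminium at C3 inside a five-membered alanate, and iodinolysis with retention gives the Z-iodide (iodine cis to CH2OH).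

Step 2
Reactants: 3 (Z)-3-iodobut-2-en-1-ol
Product: 4 (Z)-tert-butyl[(3-iodobut-2-en-1-yl)oxy]dimethylsilane
Conditions: TBSCl, imidazole, CH2Cl2, 0 °C → rt
Reagents that add atoms: tert-butyldimethylsilyl chloride, CC(C)(C)[Si](C)(C)Cl
Why: Standard silylation of a primary allylic alcohol; the ether masks C11–OH through the Pd, boron and acylation steps.

Step 3
Reactants: 5 2,2-dimethylbut-3-enoic acid
Product: 8 3,3-dimethylpent-4-en-2-one, via lithium carboxylate 6 (not isolated), via dilithium gem-diolate 7 (not isolated)
Conditions: MeLi (2.2 equiv), Et2O, 0 °C → rt; inverse quench into cold aq. NH4Cl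
Reagents that add atoms: methyllithium, [Li]C
Why: Methyl ketone synthesis from a carboxylic acid: addition of MeLi to the lithium carboxylate stops at the gem-diolate, which collapses to the ketone only on work-up; the quaternary α-carbon excludes enolisation on that side.

Step 4
Reactants: 4 (Z)-silyl ether; 8 3,3-dimethylpent-4-en-2-one
Product: 9 (4E,6Z)-8-[(tert-butyldimethylsilyl)oxy]-3,3,6-trimethylocta-4,6-dien-2-one
Conditions: Pd(OAc)2 (5 mol%), Bu4NCl, K2CO3, DMF, 50 °C (8 in excess)
Reagents that add atoms: none
Why: Jeffery-type Mizoroki–Heck coupling: the alkenylpalladium adds to the terminal carbon of the neopentyl vinyl group and syn-β-hydride elimination can only give the conjugated E-alkene (no hydrogen on the quaternary side), while the Z-geometry of the iodide is retained.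

Step 5
Reactants: 10 prop-2-yn-1-ol
Product: 12 (E)-3-iodo-2-methylprop-2-en-1-ol, via alkenylalane 11 (not isolated)
Conditions: Me3Al (3 equiv), Cp2ZrCl2 (0.25 equiv), CH2Cl2, 0 °C → rt; then I2, THF, −30 → 0 °C
Reagents that add atoms: trimethylaluminium, C[Al](C)C; iodine, II
Why: Negishi zirconium-catalysed carboalumination adds Me–Al syn across the alkyne with aluminium at the terminus, and iodinolysis with retention gives the E-iodide (iodine trans to CH2OH).

Step 6
Reactants: 12 (E)-3-iodo-2-methylprop-2-en-1-ol
Product: 13 (E)-3-iodo-2-methylprop-2-enal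
Conditions: activated MnO2, CH2Cl2, rt; used directly
Reagents that add atoms: none
Why: MnO2 oxidation of an allylic alcohol to the enal under neutral conditions leaves the vinyl iodide and the alkene geometry untouched.

Step 7
Reactants: 14 (E)-2-methylbut-2-en-1-ol
Product: 15 [(2R,3R)-2,3-dimethyloxiran-2-yl]methanol
Conditions: Ti(OiPr)4 (10 mol%), D-(−)-DIPT (12 mol%), TBHP, 4 Å MS, CH2Cl2, −20 °C
Reagents that add atoms: tert-butyl hydroperoxide, CC(C)(C)OO
Why: Sharpless asymmetric epoxidation; D-(−)-tartrate should deliver oxygen to the face that gives the (2R,3R)-epoxy alcohol (the L-(+)-tartrate gives the 2S,3S series for E-allylic alcohols), and the E-alkene fixes the cis relation of the two methyl groups.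

Step 8
Reactants: 15 [(2R,3R)-2,3-dimethyloxiran-2-yl]methanol
Product: 16 (2S,3R)-2,3-dimethyloxirane-2-carboxylic acid
Conditions: TEMPO (0.2 equiv), PhI(OAc)2 (2.2 equiv), MeCN/H2O 1:1, rt
Reagents that add atoms: water, O
Why: TEMPO/PhI(OAc)2 oxidation of the primary alcohol through the aldehyde hydrate to the acid leaves the trisubstituted epoxide and both stereocentres untouched (the C2 descriptor becomes S only through CIP priority).

Step 9
Reactants: 9 East methyl ketone; 13 (E)-3-iodo-2-methylprop-2-enal
Product: 19 (1E,3R,7E,9Z)-11-[(tert-butyldimethylsilyl)oxy]-3-hydroxy-1-iodo-2,6,6,9-tetramethylundeca-1,7,9-trien-5-one, via boron enolate 17 (not isolated), via boron aldolate 18 (not isolated)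
Conditions: (−)-Ipc2BCl, Et3N, Et2O, 0 °C; then 13, −78 → −20 °C; pH 7 buffer, MeOH, H2O2, 0 °C
Reagents that add atoms: none
Why: Paterson boron aldol of a methyl ketone with a single enolisable site and an enal acceptor; the Ipc ligands of the (−)-reagent are expected to direct attack to the Re face of 13 through the boat-like transition state typical of methyl-ketone boron enolates, which sets 3R.

Step 10
Reactants: 19 aldol adduct
Product: 20 (1E,3R,5R,7E,9Z)-11-[(tert-butyldimethylsilyl)oxy]-1-iodo-2,6,6,9-tetramethylundeca-1,7,9-triene-3,5-diol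
Conditions: Me4NBH(OAc)3, MeCN/AcOH 1:1, −30 → −20 °C
Reagents that add atoms: none
Why: Evans–Saksena reduction: the C3 hydroxyl binds the triacetoxyborohydride and delivers hydride intramolecularly through a chair transition state, which gives the 1,3-anti diol and sets 5R.

Step 11
Reactants: 20 anti-diol; 21 angelic acid
Product: 23 (1E,3R,5R,7E,9Z)-11-[(tert-butyldimethylsilyl)oxy]-5-hydroxy-1-iodo-2,6,6,9-tetramethylundeca-1,7,9-trien-3-yl (Z)-2-methylbut-2-enoate, via angelic mixed anhydride 22 (not isolated)
Conditions: 21, 2,4,6-trichlorobenzoyl chloride, Et3N, toluene, rt; then 20, toluene, 60 °C (no DMAP)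
Reagents that add atoms: none
Why: Yamaguchi-type acylation with the preformed angelic 2,4,6-trichlorobenzoic anhydride (DMAP-free, to avoid Z→E isomerisation); the allylic C3 hydroxyl should react in preference to the neopentyl C5 hydroxyl next to the quaternary carbon.

Step 12
Reactants: 23 C3 mono-angelate; 16 (2S,3R)-2,3-dimethyloxirane-2-carboxylic acid
Product: 25 (1E,3R,5R,7E,9Z)-11-[(tert-butyldimethylsilyl)oxy]-1-iodo-2,6,6,9-tetramethylundeca-1,7,9-triene-3,5-diyl 3-[(Z)-2-methylbut-2-enoate] 5-[(2S,3R)-2,3-dimethyloxirane-2-carboxylate], via epoxy mixed anhydride 24 (not isolated)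
Conditions: 16, 2,4,6-trichlorobenzoyl chloride, Et3N, THF, rt; then 23, DMAP, toluene, 40 °C
Reagents that add atoms: none
Why: Yamaguchi esterification (DMAP-activated mixed anhydride) of the remaining hindered secondary alcohol; coupling with the enantiopure acid also turns any minor enantiomer carried from step 9 into a diastereomer that can be removed by chromatography.

Step 13
Reactants: 25 diester silyl ether
Product: 26 (1E,3R,5R,7E,9Z)-11-hydroxy-1-iodo-2,6,6,9-tetramethylundeca-1,7,9-triene-3,5-diyl 3-[(Z)-2-methylbut-2-enoate] 5-[(2S,3R)-2,3-dimethyloxirane-2-carboxylate]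
Conditions: HF·pyridine, pyridine, THF, 0 °C
Reagents that add atoms: none
Why: Buffered HF·pyridine cleaves the primary allylic TBS ether, while the two esters and the electron-poor glycidate epoxide should survive.

Step 14
Reactants: 26 allylic alcohol
Product: 27 (2Z,4E,7R,9R,10E)-11-iodo-3,6,6,10-tetramethyl-1-oxoundeca-2,4,10-triene-7,9-diyl 7-[(2S,3R)-2,3-dimethyloxirane-2-carboxylate] 9-[(Z)-2-methylbut-2-enoate]
Conditions: activated MnO2, CH2Cl2, rt, dark
Reagents that add atoms: none
Why: MnO2 oxidation of the allylic alcohol to the dienal under neutral conditions; partial Z/E leakage at the enal would be harmless because step 17 is stereoconvergent at C9=C10.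

Step 15
Reactants: 27 seco iodo-dienal
Product: 28 (2Z,4E,7R,9R,10E)-1-hydroxy-3,6,6,10-tetramethylcycloundeca-2,4,10-triene-7,9-diyl 7-[(2S,3R)-2,3-dimethyloxirane-2-carboxylate] 9-[(Z)-2-methylbut-2-enoate] (C1 epimers)
Conditions: CrCl2 (10 equiv), NiCl2 (0.1 equiv), degassed DMSO, slow addition of 27 to 2 mM, rt
Reagents that add atoms: none
Why: Intramolecular Nozaki–Hiyama–Kishi reaction: Ni-catalysed formation of the alkenylchromium(III) species from the vinyl iodide and its chemoselective addition to the aldehyde under high dilution closes the 11-membered ring (C1–C11); esters and epoxide are inert to Cr(II), and the new carbinol centre is erased in step 16.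

Step 16
Reactants: 28 macrocyclic doubly allylic alcohol
Product: 29 (2Z,4E,7R,9R,10E)-3,6,6,10-tetramethyl-1-oxocycloundeca-2,4,10-triene-7,9-diyl 7-[(2S,3R)-2,3-dimethyloxirane-2-carboxylate] 9-[(Z)-2-methylbut-2-enoate]
Conditions: Dess–Martin periodinane, NaHCO3, CH2Cl2, 0 °C → rt, dark
Reagents that add atoms: none
Why: Dess–Martin oxidation of the doubly allylic alcohol gives the cross-conjugated trienone under buffered, non-acidic conditions that avoid Nazarov-type ionisation.

Step 17
Reactants: 29 macrocyclic trienone diester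
Product: 30 target CNP0149458.1 (humulane numbering 1R,2R,3R,5R,7S,8R; 3-O-angeloyl, 5-O-[(2S,3R)-2,3-dimethyloxirane-2-carbonyl])
Conditions: Ir[dF(CF3)ppy]2(dtbbpy)PF6 (2 mol%), degassed MeCN, 2 mM, 450 nm LEDs, 20 °C
Reagents that add atoms: none
Why: Triplet energy transfer from the excited Ir complex populates the lowest, dienone-centred triplet of 29 (which relaxes by twisting about C7=C8/C9=C10, so 9E and 9Z forms converge), its terminus C7 bonds to the unsubstituted enone carbon C1 to give a triplet 1,4-biradical (tertiary radical at C2, oxypentadienyl radical over C8–C10–O), and after intersystem crossing C2 couples with C8. The closest known reaction types are the light-induced transannular crossed [2+2] cycloaddition of cross-conjugated humulene dienones to bridged cyclobutanes and the visible-light, energy-transfer sensitised intramolecular enone/diene–alkene [2+2] cycloaddition that gives 1,3-bridged (crossed) cyclobutanes. Ring closure: the C1–C7 bond is a transannular 6-exo (at the same time 7-endo) closure that forms the cyclohexenone and the seven-membered ring, and the C2–C8 bond is the 1,4-biradical recombination that closes the cyclobutane. Of the four new stereocentres (C1, C2, C7, C8) only one relative configuration is attainable, because the enone bridge must span the cyclobutane 1,3 on one face and the C3–C6 chain 1,3 on the other, so the stepwise closure is stereoconvergent; their absolute sense is controlled by the resident C3 and C5 centres, since only one pairing of the two alkene faces keeps both acyloxy groups on the periphery of the folded ring with the carbinol hydrogens turned inward, whereas the other pairing would force both esters into the ring. The step needs crossed (C1–C7/C2–C8) rather than straight (C1–C8/C2–C7) regiochemistry, which should be secured because first bonding of the CH carbon C1 to the diene terminus C7 gives the most stabilised biradical and avoids joining the fully substituted C2 to the neopentyl C7 next to the C6 quaternary centre, and the C2 radical then reaches only C8 to give the conjugated product enone. It also needs chemoselective excitation, secured by the sensitizer (triplet energy about 61 kcal/mol, 450 nm), which can address only the trienone, so the angelate (no Z/E scrambling), the glycidate and the product cyclohexenone (no secondary 1,3-acyl shift) stay in the ground state.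

**Compound list**

1 | but-2-yn-1-ol | CC#CCO | starting material
2 | sodium cyclic alkenylalanate, 2,2-bis(2-methoxyethoxy)-3-methyl-2,5-dihydro-1,2-oxaaluminol-2-ide (Al on C3, cis to CH2O; not isolated) | CC1=CCO[Al-]1(OCCOC)OCCOC.[Na+] | intermediate
3 | (Z)-3-iodobut-2-en-1-ol | C/C(I)=C/CO | intermediate
4 | (Z)-tert-butyl[(3-iodobut-2-en-1-yl)oxy]dimethylsilane | C/C(I)=C/CO[Si](C)(C)C(C)(C)C | intermediate
5 | 2,2-dimethylbut-3-enoic acid | C=CC(C)(C)C(=O)O | starting material
6 | lithium 2,2-dimethylbut-3-enoate (not isolated) | [Li+].[O-]C(=O)C(C)(C)C=C | intermediate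
7 | dilithium 3,3-dimethylpent-4-ene-2,2-diolate (not isolated) | [Li+].[Li+].CC([O-])([O-])C(C)(C)C=C | intermediate
8 | 3,3-dimethylpent-4-en-2-one | CC(=O)C(C)(C)C=C | intermediate
9 | (4E,6Z)-8-[(tert-butyldimethylsilyl)oxy]-3,3,6-trimethylocta-4,6-dien-2-one | CC(=O)C(C)(C)/C=C/C(C)=C\CO[Si](C)(C)C(C)(C)C | intermediate
10 | prop-2-yn-1-ol | C#CCO | starting material
11 | (E)-alkenylalane, dimethyl{(1E)-3-[(dimethylalumanyl)oxy]-2-methylprop-1-en-1-yl}alumane (not isolated) | C[Al](C)/C=C(\C)CO[Al](C)C | intermediate
12 | (E)-3-iodo-2-methylprop-2-en-1-ol | OC/C(C)=C/I | intermediate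
13 | (E)-3-iodo-2-methylprop-2-enal | O=C/C(C)=C/I | intermediate
14 | (E)-2-methylbut-2-en-1-ol (tiglyl alcohol) | C/C=C(\C)CO | starting material
15 | [(2R,3R)-2,3-dimethyloxiran-2-yl]methanol | OC[C@@]1(C)O[C@@H]1C | intermediate
16 | (2S,3R)-2,3-dimethyloxirane-2-carboxylic acid | OC(=O)[C@@]1(C)O[C@@H]1C | intermediate
17 | diisopinocampheylboron enolate of 9 (enol borinate at the methyl terminus; not isolated) | C=C(OB([C@@H]1C[C@@H]2C[C@@H](C2(C)C)[C@H]1C)[C@@H]1C[C@@H]2C[C@@H](C2(C)C)[C@H]1C)C(C)(C)/C=C/C(C)=C\CO[Si](C)(C)C(C)(C)C | intermediate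
18 | diisopinocampheylboron aldolate of 19 (3-O-borinate; not isolated) | I/C=C(\C)[C@H](OB([C@@H]1C[C@@H]2C[C@@H](C2(C)C)[C@H]1C)[C@@H]1C[C@@H]2C[C@@H](C2(C)C)[C@H]1C)CC(=O)C(C)(C)/C=C/C(C)=C\CO[Si](C)(C)C(C)(C)C | intermediate
19 | (1E,3R,7E,9Z)-11-[(tert-butyldimethylsilyl)oxy]-3-hydroxy-1-iodo-2,6,6,9-tetramethylundeca-1,7,9-trien-5-one | I/C=C(\C)[C@H](O)CC(=O)C(C)(C)/C=C/C(C)=C\CO[Si](C)(C)C(C)(C)C | intermediate
20 | (1E,3R,5R,7E,9Z)-11-[(tert-butyldimethylsilyl)oxy]-1-iodo-2,6,6,9-tetramethylundeca-1,7,9-triene-3,5-diol | I/C=C(\C)[C@H](O)C[C@@H](O)C(C)(C)/C=C/C(C)=C\CO[Si](C)(C)C(C)(C)C | intermediate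
21 | angelic acid, (Z)-2-methylbut-2-enoic acid | C/C=C(/C)C(=O)O | starting material
22 | (Z)-2-methylbut-2-enoic 2,4,6-trichlorobenzoic anhydride (not isolated) | C/C=C(/C)C(=O)OC(=O)c1c(Cl)cc(Cl)cc1Cl | intermediate
23 | C3 mono-angelate of 20 (5-OH free; 1E,3R,5R,7E,9Z) | I/C=C(\C)[C@H](OC(=O)/C(C)=C\C)C[C@@H](O)C(C)(C)/C=C/C(C)=C\CO[Si](C)(C)C(C)(C)C | intermediate
24 | (2S,3R)-2,3-dimethyloxirane-2-carboxylic 2,4,6-trichlorobenzoic anhydride (not isolated) | O=C(OC(=O)c1c(Cl)cc(Cl)cc1Cl)[C@@]1(C)O[C@@H]1C | intermediate
25 | 3-O-angeloyl 5-O-[(2S,3R)-2,3-dimethyloxirane-2-carbonyl] diester of 20 (C11–OTBS) | I/C=C(\C)[C@H](OC(=O)/C(C)=C\C)C[C@@H](OC(=O)[C@@]1(C)O[C@@H]1C)C(C)(C)/C=C/C(C)=C\CO[Si](C)(C)C(C)(C)C | intermediate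
26 | diester 25 with free C11 allylic alcohol | I/C=C(\C)[C@H](OC(=O)/C(C)=C\C)C[C@@H](OC(=O)[C@@]1(C)O[C@@H]1C)C(C)(C)/C=C/C(C)=C\CO | intermediate
27 | seco iodo-dienal, (2Z,4E,7R,9R,10E)-11-iodo-3,6,6,10-tetramethyl-1-oxoundeca-2,4,10-triene-7,9-diyl 7-[(2S,3R)-2,3-dimethyloxirane-2-carboxylate] 9-[(Z)-2-methylbut-2-enoate] | I/C=C(\C)[C@H](OC(=O)/C(C)=C\C)C[C@@H](OC(=O)[C@@]1(C)O[C@@H]1C)C(C)(C)/C=C/C(C)=C\C=O | intermediate
28 | macrocyclic alcohol, (2Z,4E,7R,9R,10E)-1-hydroxy-3,6,6,10-tetramethylcycloundeca-2,4,10-triene-7,9-diyl 7-[(2S,3R)-2,3-dimethyloxirane-2-carboxylate] 9-[(Z)-2-methylbut-2-enoate], C1 epimers | OC1/C=C(\C)[C@H](OC(=O)/C(C)=C\C)C[C@@H](OC(=O)[C@@]2(C)O[C@@H]2C)C(C)(C)/C=C/C(C)=C\1 | intermediate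
29 | macrocyclic trienone, (2Z,4E,7R,9R,10E)-3,6,6,10-tetramethyl-1-oxocycloundeca-2,4,10-triene-7,9-diyl 7-[(2S,3R)-2,3-dimethyloxirane-2-carboxylate] 9-[(Z)-2-methylbut-2-enoate] | O=C1/C=C(\C)[C@H](OC(=O)/C(C)=C\C)C[C@@H](OC(=O)[C@@]2(C)O[C@@H]2C)C(C)(C)/C=C/C(C)=C\1 | intermediate
30 | CNP0149458.1, tricyclic enone diester (cyclobutane bridged 1,3 by the enone and by the diester chain) | C/C=C(/C)C(=O)O[C@@H]1C[C@@H](OC(=O)[C@@]2(C)O[C@@H]2C)C(C)(C)[C@@H]2[C@H]3C(=O)C=C(C)[C@@H]2[C@]31C | target

**Step count**

Total: 17 steps. Longest linear sequence: 12 steps (1, 2, 4, 9–17, from but-2-yn-1-ol).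

**Steps most likely to fail, with fallbacks**

Step 17. What may go wrong: straight (C1–C8/C2–C7) closure or oxyallyl/Nazarov-type and E/Z-only channels of the cross-conjugated divinyl ketone competing with the crossed closure, or poor facial selectivity across the folded ring. Fallback, setting out from 28 and returning at 30: the cycloaddition is run one oxidation level lower. The doubly allylic alcohol 28 is irradiated under the same energy-transfer conditions (Ir sensitizer, 450 nm, degassed MeCN). The chromophore is then the isolated 1,3-diene C7=C8–C9=C10, the divinyl-ketone channels are absent, and the diene triplet adds across C1=C2 (C7–C1, then C8–C2) to give the tricyclic allylic alcohol F1 (C11 carbinol, epimers). Dess–Martin oxidation of this allylic alcohol gives 30.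

Step 15. What may go wrong: oligomerisation or reductive loss of the iodide outrunning the strained 11-membered ring closure in the Cr(II)/aldehyde manifold. Fallback, setting out from 27 and returning at 29: the ring is closed by a Pd-catalysed acyl–alkenyl coupling that delivers the ketone directly. Pd-catalysed stannylation of the vinyl iodide (hexamethylditin, Pd(PPh3)4, toluene, 60 °C) gives the trimethylstannyl dienal F2. Pinnick oxidation (NaClO2, NaH2PO4, excess 2-methyl-2-butene) gives the stannyl dienoic acid F3. Ghosez reagent (1-chloro-N,N,2-trimethylprop-1-en-1-amine, CH2Cl2) gives the acid chloride F4, which is cyclised without isolation by intramolecular acyl-Stille coupling (Pd2(dba)3, tri(2-furyl)phosphine, toluene, high dilution) to trienone 29.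

Step 11. What may go wrong: insufficient discrimination between the two hydroxyls (bis-acylation or acylation at C5) or Z→E isomerisation of the angeloyl group under forcing conditions. Fallback, setting out from 19 and returning at 23: the order of acylation and reduction is inverted, so no site selection is needed. Aldol 19, which has only the C3 hydroxyl, is acylated with mixed anhydride 22 to give the β-angeloyloxy ketone F5. The C5 ketone is then reduced under reagent control by Corey–Bakshi–Shibata reduction ((S)-Me-CBS, catecholborane, toluene, −78 °C; the tert-alkyl side is the large group), which should give the 5R alcohol 23.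

Further compounds
F1 | step 17 | tricyclic allylic alcohol, 30 with the ring ketone (C11) as CH–OH, epimers | C/C=C(/C)C(=O)O[C@@H]1C[C@@H](OC(=O)[C@@]2(C)O[C@@H]2C)C(C)(C)[C@@H]2[C@H]3C(O)C=C(C)[C@@H]2[C@]31C
F2 | step 15 | trimethylstannyl dienal, 27 with SnMe3 in place of iodine (10E retained) | C[Sn](C)(C)/C=C(\C)[C@H](OC(=O)/C(C)=C\C)C[C@@H](OC(=O)[C@@]1(C)O[C@@H]1C)C(C)(C)/C=C/C(C)=C\C=O
F3 | step 15 | stannyl dienoic acid, F2 with CO2H in place of CHO | C[Sn](C)(C)/C=C(\C)[C@H](OC(=O)/C(C)=C\C)C[C@@H](OC(=O)[C@@]1(C)O[C@@H]1C)C(C)(C)/C=C/C(C)=C\C(=O)O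
F4 | step 15 | stannyl dienoyl chloride, F3 as acid chloride | C[Sn](C)(C)/C=C(\C)[C@H](OC(=O)/C(C)=C\C)C[C@@H](OC(=O)[C@@]1(C)O[C@@H]1C)C(C)(C)/C=C/C(C)=C\C(=O)Cl
F5 | step 11 | (1E,3R,7E,9Z)-11-[(tert-butyldimethylsilyl)oxy]-1-iodo-2,6,6,9-tetramethyl-5-oxoundeca-1,7,9-trien-3-yl (Z)-2-methylbut-2-enoate | I/C=C(\C)[C@H](OC(=O)/C(C)=C\C)CC(=O)C(C)(C)/C=C/C(C)=C\CO[Si](C)(C)C(C)(C)C
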